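**Plan**

- Cuts, in retrosynthetic order: the C3–O ester bond (side chain as (Z)-2-(acetoxymethyl)but-2-enoic acid), then the C2–C3 bond of the dihydrofuran ring, then the aryl O–alkenyl and aryl–CH2OH bonds, back to 1-(5-bromo-2,4-dihydroxyphenyl)ethanone.
- Enabling feature: C3 carries OH, and C2 carries both the ring oxygen O1 and an isopropenyl group. The array C3(OH)–C2(O1)–C(CH3)=CH2 is the product pattern of a γ-oxyallylboration of an aldehyde. O1 and C3 sit ortho on the benzene ring (C7a, C3a), so the addition can be intramolecular and close the five-membered ring.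
- Forward: the benzene ring is bought. The non-chelated 4-OH is joined to a C4 arm by addition–elimination, and the arm is taken to an (E)-γ-aryloxyallyl pinacol boronate while the future C3 is carried as CH2OH. Oxidation to the aldehyde and acid-catalysed allylboration then close the dihydrofuran ring, create both stereocentres and unveil the isopropenyl group and the C3 hydroxyl in one operation.
- Stereochemistry: C3 comes from the chiral phosphoric acid (face of the formyl group); C2 is relayed from the E enol ether geometry through the closed chair transition state (trans). The Z side-chain alkene comes from α-iodination of (E)-crotonaldehyde and a stereoretentive lithiation–carboxylation.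
- End game: phenol silylation, base-mediated acylation without nucleophilic catalyst, desilylation.

Key step: step 7

Assumption: (R)-TRIP is taken to direct the tethered allylboronate to the Re face of the formyl group, as it does with untethered pinacol allylboronates and aryl aldehydes; should the sense prove opposite, the (S) acid is used.

**Route**

Step 1
Reactants: 1 prop-2-yn-1-ol
Product: 3 (2E)-3-iodo-2-methylprop-2-en-1-ol, via alkenylalane 2 (not isolated)
Conditions: AlMe3 (3 equiv), Cp2ZrCl2 (25 mol %), CH2Cl2, 0 °C to rt; then I2, THF, −30 to 0 °C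
Reagents that add atoms: trimethylaluminium C[Al](C)C; iodine II
Why: Negishi carboalumination adds CH3 and Al syn across the terminal alkyne (CH3 to the internal carbon), and iodinolysis with retention should give the E iodide.

Step 2
Reactants: 3 (2E)-3-iodo-2-methylprop-2-en-1-ol
Product: 4 (2E)-3-iodo-2-methylprop-2-enal
Conditions: MnO2, CH2Cl2, rt
Reagents that add atoms: none
Why: MnO2 oxidation of an allylic alcohol should leave the vinyl iodide and its geometry untouched.

Step 3
Reactants: 5 1-(5-bromo-2,4-dihydroxyphenyl)ethan-1-one; 4 (2E)-3-iodo-2-methylprop-2-enal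
Product: 6 (2E)-3-(4-acetyl-2-bromo-5-hydroxyphenoxy)-2-methylprop-2-enal
Conditions: K2CO3 (1.1 equiv), DMF, 0 °C to rt
Reagents that add atoms: none
Why: Nucleophilic vinylic substitution (addition–elimination) of the more acidic, non-chelated 4-phenoxide on the β-iodo enal should leave the hydrogen-bonded 2-OH free and give the thermodynamic E enol ether, because the intermediate enolate can rotate before iodide leaves.

Step 4
Reactants: 6 (2E)-3-(4-acetyl-2-bromo-5-hydroxyphenoxy)-2-methylprop-2-enal
Product: 7 1-(5-bromo-2-hydroxy-4-{[(1E)-3-hydroxy-2-methylprop-1-en-1-yl]oxy}phenyl)ethan-1-one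
Conditions: NaBH4, EtOH–THF, −20 °C; pH 7 buffer
Reagents that add atoms: none
Why: Borohydride 1,2-reduction of the aldehyde should be much faster than reduction of the aryl ketone, which is deactivated as its hydrogen-bonded phenoxide; the alkene geometry is not touched and the acid-sensitive product is worked up neutral.

Step 5
Reactants: 7 1-(5-bromo-2-hydroxy-4-{[(1E)-3-hydroxy-2-methylprop-1-en-1-yl]oxy}phenyl)ethan-1-one
Product: 8 1-[2-hydroxy-5-(hydroxymethyl)-4-{[(1E)-3-hydroxy-2-methylprop-1-en-1-yl]oxy}phenyl]ethan-1-one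
Conditions: Bu3SnCH2OH, Pd(PPh3)4 (5 mol %), dioxane, 100 °C
Reagents that add atoms: (tributylstannyl)methanol OC[Sn](CCCC)(CCCC)CCCC
Why: Stille coupling of the aryl bromide with the hydroxymethylstannane brings in the future C3 at the alcohol oxidation level under neutral conditions that free hydroxyl groups and the unactivated allylic alcohol tolerate.

Step 6
Reactants: 8 1-[2-hydroxy-5-(hydroxymethyl)-4-{[(1E)-3-hydroxy-2-methylprop-1-en-1-yl]oxy}phenyl]ethan-1-one
Product: 9 1-[2-hydroxy-5-(hydroxymethyl)-4-{[(1E)-2-methyl-3-(4,4,5,5-tetramethyl-1,3,2-dioxaborolan-2-yl)prop-1-en-1-yl]oxy}phenyl]ethan-1-one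
Conditions: B2pin2 (1.2 equiv), [Pd(MeCN)4](BF4)2 (5 mol %), DMSO–MeOH, rt
Reagents that add atoms: bis(pinacolato)diboron CC1(C)OB(OC1(C)C)B1OC(C)(C)C(C)(C)O1
Why: Palladium-catalysed borylation of an allylic alcohol ionises only the allylic C–OH (not the benzylic one) to an η3-allyl complex and transfers boron to the unsubstituted CH2 terminus, so the E enol ether with boron on CH2 should result.

Step 7
Reactants: 9 1-[2-hydroxy-5-(hydroxymethyl)-4-{[(1E)-2-methyl-3-(4,4,5,5-tetramethyl-1,3,2-dioxaborolan-2-yl)prop-1-en-1-yl]oxy}phenyl]ethan-1-one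
Product: 12 1-[(2R,3S)-3,6-dihydroxy-2-(prop-1-en-2-yl)-2,3-dihydro-1-benzofuran-5-yl]ethan-1-one, via aldehyde 10 (not isolated), via borate ester 11 (not isolated)
Conditions: MnO2, CH2Cl2, 0 °C, cold filtration; then (R)-TRIP [(R)-3,3′-bis(2,4,6-triisopropylphenyl)-1,1′-binaphthyl-2,2′-diyl hydrogen phosphate] (5 mol %), 4 Å MS, toluene, −30 °C; aq. NaHCO3
Reagents that add atoms: none
Why: Proposed new method: after MnO2 oxidation of the benzylic alcohol, the chiral phosphoric acid should bind a boronate oxygen through P–OH and the formyl C–H through P=O, so that the γ-carbon of the allylboronate (the O-bearing enol ether carbon) adds to the formyl carbon through a closed six-membered Zimmerman–Traxler array, the C=C shifting to become the isopropenyl group and boron ending on the C3 oxygen; the closest known reaction types are the chiral phosphoric acid-catalysed intermolecular allylboration of aryl aldehydes with pinacol allylboronates and the uncatalysed intramolecular allylboration of γ-(formylalkoxy)allylboronates to trans-2-alkenyl-3-hydroxy cyclic ethers. The dihydrofuran ring closes in a 5-exo-trig mode at the formyl carbon, with the enol ether double bond exocyclic to the new ring. C2 is controlled by the E geometry of the enol ether (aryloxy group and aldehyde aryl group both pseudo-equatorial in the chair), which should place the isopropenyl and hydroxyl groups trans; C3 is controlled by the catalyst, attack on the Re face corresponding to 3S and hence 2R. The step needs γ over α regioselectivity (boron sits on the CH2 terminus of a pinacol ester that does not undergo 1,3-shift), aldehyde over ketone chemoselectivity (the acetyl group is a hydrogen-bonded ketone out of reach of the tether) and catalysed over background reaction (the aldehyde is generated cold and used at once at −30 °C).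

Step 8
Reactants: 12 1-[(2R,3S)-3,6-dihydroxy-2-(prop-1-en-2-yl)-2,3-dihydro-1-benzofuran-5-yl]ethan-1-one
Product: 13 1-[(2R,3S)-6-[(tert-butyldimethylsilyl)oxy]-3-hydroxy-2-(prop-1-en-2-yl)-2,3-dihydro-1-benzofuran-5-yl]ethan-1-one
Conditions: TBSCl (1.1 equiv), Et3N, DMF, 0 °C
Reagents that add atoms: tert-butyldimethylsilyl chloride CC(C)(C)[Si](C)(C)Cl
Why: The phenol is silylated through its phenoxide far faster than the hindered secondary benzylic alcohol, which would need a nucleophilic catalyst.

Step 9
Reactants: 14 (2E)-but-2-enal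
Product: 15 (2Z)-2-iodobut-2-enal
Conditions: I2, K2CO3, DMAP (20 mol %), THF–H2O, rt
Reagents that add atoms: iodine II
Why: Amine-catalysed α-iodination of an enal (Baylis–Hillman-type addition, iodination of the enolate, loss of the amine) keeps CH3 trans to CHO and so should give the Z iodide.

Step 10
Reactants: 15 (2Z)-2-iodobut-2-enal
Product: 16 (2Z)-2-iodobut-2-en-1-ol
Conditions: NaBH4, CeCl3·7H2O, MeOH, 0 °C
Reagents that add atoms: none
Why: Luche reduction gives clean 1,2-reduction without touching the vinyl iodide or its geometry.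

Step 11
Reactants: 16 (2Z)-2-iodobut-2-en-1-ol
Product: 18 (2Z)-2-(hydroxymethyl)but-2-enoic acid, via dilithio species 17 (not isolated)
Conditions: n-BuLi (1.05 equiv), Et2O, −78 °C; t-BuLi (2.1 equiv), −78 °C; CO2; aq. HCl
Reagents that add atoms: carbon dioxide O=C=O
Why: O-deprotonation followed by iodine–lithium exchange gives a configurationally stable vinyllithium (a lithium alkoxide is too poor a leaving group for β-elimination), and carboxylation with retention should place CH3 cis to CO2H.

Step 12
Reactants: 18 (2Z)-2-(hydroxymethyl)but-2-enoic acid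
Product: 19 (2Z)-2-(acetoxymethyl)but-2-enoic acid
Conditions: Ac2O, pyridine, CH2Cl2, 0 °C to rt; then H2O
Reagents that add atoms: acetic anhydride CC(=O)OC(C)=O
Why: O-acetylation of the primary alcohol without a strongly nucleophilic catalyst should avoid Z to E isomerisation, and any mixed anhydride is hydrolysed in the aqueous work-up.

Step 13
Reactants: 13 1-[(2R,3S)-6-[(tert-butyldimethylsilyl)oxy]-3-hydroxy-2-(prop-1-en-2-yl)-2,3-dihydro-1-benzofuran-5-yl]ethan-1-one; 19 (2Z)-2-(acetoxymethyl)but-2-enoic acid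
Product: 22 (2R,3S)-5-acetyl-6-[(tert-butyldimethylsilyl)oxy]-2-(prop-1-en-2-yl)-2,3-dihydro-1-benzofuran-3-yl (2Z)-2-(acetoxymethyl)but-2-enoate, via mixed anhydride 20 (not isolated), via lithium alkoxide 21 (not isolated)
Conditions: 19, 2,4,6-Cl3C6H2COCl, Et3N, THF, 0 °C; separately 13, LiN(SiMe3)2 (1.0 equiv), THF, −78 °C; then combine, −78 to −20 °C
Reagents that add atoms: none
Why: Yamaguchi-type mixed anhydride acylation of a preformed lithium alkoxide attacks the less hindered alkenoyl carbonyl without a nucleophilic amine catalyst, so the Z alkene and the allylic acetate should survive, and C3 keeps its configuration because only the O–H bond is broken.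

Step 14
Reactants: 22 (2R,3S)-5-acetyl-6-[(tert-butyldimethylsilyl)oxy]-2-(prop-1-en-2-yl)-2,3-dihydro-1-benzofuran-3-yl (2Z)-2-(acetoxymethyl)but-2-enoate
Product: 23 (2R,3S)-5-acetyl-6-hydroxy-2-(prop-1-en-2-yl)-2,3-dihydro-1-benzofuran-3-yl (2Z)-2-(acetoxymethyl)but-2-enoate
Conditions: Bu4NF (1.1 equiv), AcOH (1.5 equiv), THF, 0 °C
Reagents that add atoms: none
Why: Fluoride cleaves the aryl silyl ether, which is activated by the ortho acetyl group, and the acetic acid buffer keeps a free phenoxide para to the benzylic ester from building up, so the esters should survive.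

**Compound list**

1 | prop-2-yn-1-ol | C#CCO | starting material
2 | dimethylaluminium alkoxide of 3-(dimethylalumanyl)-2-methylprop-2-en-1-ol, Al cis to CH3 | C[Al](C)OC/C(C)=C/[Al](C)C | intermediate
3 | (2E)-3-iodo-2-methylprop-2-en-1-ol | OC/C(C)=C/I | intermediate
4 | (2E)-3-iodo-2-methylprop-2-enal | O=C/C(C)=C/I | intermediate
5 | 1-(5-bromo-2,4-dihydroxyphenyl)ethan-1-one | CC(=O)c1cc(Br)c(O)cc1O | starting material
6 | (2E)-3-(4-acetyl-2-bromo-5-hydroxyphenoxy)-2-methylprop-2-enal | CC(=O)c1cc(Br)c(O/C=C(\C)C=O)cc1O | intermediate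
7 | 1-(5-bromo-2-hydroxy-4-{[(1E)-3-hydroxy-2-methylprop-1-en-1-yl]oxy}phenyl)ethan-1-one | CC(=O)c1cc(Br)c(O/C=C(\C)CO)cc1O | intermediate
8 | 1-[2-hydroxy-5-(hydroxymethyl)-4-{[(1E)-3-hydroxy-2-methylprop-1-en-1-yl]oxy}phenyl]ethan-1-one | CC(=O)c1cc(CO)c(O/C=C(\C)CO)cc1O | intermediate
9 | 1-[2-hydroxy-5-(hydroxymethyl)-4-{[(1E)-2-methyl-3-(4,4,5,5-tetramethyl-1,3,2-dioxaborolan-2-yl)prop-1-en-1-yl]oxy}phenyl]ethan-1-one | CC(=O)c1cc(CO)c(O/C=C(\C)CB2OC(C)(C)C(C)(C)O2)cc1O | intermediate
10 | 5-acetyl-4-hydroxy-2-{[(1E)-2-methyl-3-(4,4,5,5-tetramethyl-1,3,2-dioxaborolan-2-yl)prop-1-en-1-yl]oxy}benzaldehyde | CC(=O)c1cc(C=O)c(O/C=C(\C)CB2OC(C)(C)C(C)(C)O2)cc1O | intermediate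
11 | 2-{[(2R,3S)-5-acetyl-6-hydroxy-2-(prop-1-en-2-yl)-2,3-dihydro-1-benzofuran-3-yl]oxy}-4,4,5,5-tetramethyl-1,3,2-dioxaborolane | C=C(C)[C@H]1Oc2cc(O)c(C(C)=O)cc2[C@@H]1OB1OC(C)(C)C(C)(C)O1 | intermediate
12 | 1-[(2R,3S)-3,6-dihydroxy-2-(prop-1-en-2-yl)-2,3-dihydro-1-benzofuran-5-yl]ethan-1-one | C=C(C)[C@H]1Oc2cc(O)c(C(C)=O)cc2[C@@H]1O | intermediate
13 | 1-[(2R,3S)-6-[(tert-butyldimethylsilyl)oxy]-3-hydroxy-2-(prop-1-en-2-yl)-2,3-dihydro-1-benzofuran-5-yl]ethan-1-one | C=C(C)[C@H]1Oc2cc(O[Si](C)(C)C(C)(C)C)c(C(C)=O)cc2[C@@H]1O | intermediate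
14 | (2E)-but-2-enal | C/C=C/C=O | starting material
15 | (2Z)-2-iodobut-2-enal | C/C=C(\I)C=O | intermediate
16 | (2Z)-2-iodobut-2-en-1-ol | C/C=C(\I)CO | intermediate
17 | lithium 2-lithiobut-2-en-1-olate, Li cis to CH3 | C/C=C(\[Li])CO[Li] | intermediate
18 | (2Z)-2-(hydroxymethyl)but-2-enoic acid | C/C=C(\C(=O)O)CO | intermediate
19 | (2Z)-2-(acetoxymethyl)but-2-enoic acid | C/C=C(\C(=O)O)COC(C)=O | intermediate
20 | (2Z)-2-(acetoxymethyl)but-2-enoic 2,4,6-trichlorobenzoic anhydride | C/C=C(\C(=O)OC(=O)c1c(Cl)cc(Cl)cc1Cl)COC(C)=O | intermediate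
21 | lithium (2R,3S)-5-acetyl-6-[(tert-butyldimethylsilyl)oxy]-2-(prop-1-en-2-yl)-2,3-dihydro-1-benzofuran-3-olate | C=C(C)[C@H]1Oc2cc(O[Si](C)(C)C(C)(C)C)c(C(C)=O)cc2[C@@H]1O[Li] | intermediate
22 | (2R,3S)-5-acetyl-6-[(tert-butyldimethylsilyl)oxy]-2-(prop-1-en-2-yl)-2,3-dihydro-1-benzofuran-3-yl (2Z)-2-(acetoxymethyl)but-2-enoate | C=C(C)[C@H]1Oc2cc(O[Si](C)(C)C(C)(C)C)c(C(C)=O)cc2[C@@H]1OC(=O)/C(=C\C)COC(C)=O | intermediate
23 | (2R,3S)-5-acetyl-6-hydroxy-2-(prop-1-en-2-yl)-2,3-dihydro-1-benzofuran-3-yl (2Z)-2-(acetoxymethyl)but-2-enoate | C=C(C)[C@H]1Oc2cc(O)c(C(C)=O)cc2[C@@H]1OC(=O)/C(=C\C)COC(C)=O | target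

**Step count and risks**

Total step count: 14. Longest linear sequence: 10 steps (steps 1 to 8, 13, 14).

Steps most likely to fail:

Step 7 (proposed new method). What may go wrong: insufficient discrimination of the formyl faces by the acid when the nucleophile is tethered, or leakage through the uncatalysed cyclisation, giving material of low enantiomeric purity. The fallback sets out from 9 and comes back at 13. Oxidation with MnO2 as before and warming of aldehyde 10 in toluene without any catalyst (thermal intramolecular allylboration through the same closed transition state, a known reaction type) should give the racemic trans alcohol after hydrolysis. That is 12, formed through 11, together with the (2S,3R) alcohol F2, formed through the mirror-image borate ester F1. Silylation as in step 8 gives 13 and the (2S,3R) silyl ether F3. A kinetic resolution by acylation with isobutyric anhydride, i-Pr2NEt and a chiral isothiourea catalyst (benzotetramisole, its enantiomer chosen in a trial so that F3 reacts faster) should convert F3 into the isobutyrate F4 and leave 13, which is separated and carried on.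

Step 6. What may go wrong: acid-promoted ionisation and solvolysis of the γ-aryloxyallyl alcohol, acetal formation with the neighbouring benzylic alcohol, or loss of alkene geometry at the allylpalladium stage under the cationic, protic conditions. The fallback sets out from 8 and comes back at 9. Both primary alcohols are acetylated (Ac2O, pyridine, CH2Cl2, 0 °C) to give the diacetate F5. Borylation under neutral aprotic conditions with ligand-free Pd2(dba)3 and B2pin2 in DMSO at 50 °C, in which zerovalent palladium ionises only the allylic acetate, should give the allylboronate benzylic acetate F6. Cleavage of the benzylic acetate with K2CO3 in aqueous THF at 0 °C returns 9.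

Step 13. What may go wrong: base-induced loss of the C3 oxygen substituent with aromatisation to the benzofuran, or Z to E isomerisation and allylic transposition of the activated acyl donor. The fallback sets out from 13 and 16 and comes back at 23; it never forms an activated derivative of the acid. Alcohol 16 is silylated (TBSCl, imidazole, DMF) to the vinyl iodide silyl ether F7. Palladium-catalysed carbonylative esterification of F7 with alcohol 13 (PdCl2(PPh3)2, CO 1 atm, Et3N, DMF, 50 °C) builds the acyl group on the intact C–I bond with retention of geometry and should give the bis-silyl ester F8. HF·pyridine in THF removes both silyl groups to give the hydroxy ester F9. AcCl with 2,4,6-collidine in CH2Cl2 at −78 °C acetylates only the primary alcohol, leaving the hydrogen-bonded phenol, and gives 23.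

**Further compounds**

F1 | step 7 | 2-{[(2S,3R)-5-acetyl-6-hydroxy-2-(prop-1-en-2-yl)-2,3-dihydro-1-benzofuran-3-yl]oxy}-4,4,5,5-tetramethyl-1,3,2-dioxaborolane (not isolated) | C=C(C)[C@@H]1Oc2cc(O)c(C(C)=O)cc2[C@H]1OB1OC(C)(C)C(C)(C)O1
F2 | step 7 | 1-[(2S,3R)-3,6-dihydroxy-2-(prop-1-en-2-yl)-2,3-dihydro-1-benzofuran-5-yl]ethan-1-one | C=C(C)[C@@H]1Oc2cc(O)c(C(C)=O)cc2[C@H]1O
F3 | step 7 | 1-[(2S,3R)-6-[(tert-butyldimethylsilyl)oxy]-3-hydroxy-2-(prop-1-en-2-yl)-2,3-dihydro-1-benzofuran-5-yl]ethan-1-one | C=C(C)[C@@H]1Oc2cc(O[Si](C)(C)C(C)(C)C)c(C(C)=O)cc2[C@H]1O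
F4 | step 7 | (2S,3R)-5-acetyl-6-[(tert-butyldimethylsilyl)oxy]-2-(prop-1-en-2-yl)-2,3-dihydro-1-benzofuran-3-yl 2-methylpropanoate | C=C(C)[C@@H]1Oc2cc(O[Si](C)(C)C(C)(C)C)c(C(C)=O)cc2[C@H]1OC(=O)C(C)C
F5 | step 6 | (2E)-3-[4-acetyl-2-(acetoxymethyl)-5-hydroxyphenoxy]-2-methylprop-2-en-1-yl acetate | CC(=O)c1cc(COC(C)=O)c(O/C=C(\C)COC(C)=O)cc1O
F6 | step 6 | 5-acetyl-4-hydroxy-2-{[(1E)-2-methyl-3-(4,4,5,5-tetramethyl-1,3,2-dioxaborolan-2-yl)prop-1-en-1-yl]oxy}benzyl acetate | CC(=O)c1cc(COC(C)=O)c(O/C=C(\C)CB2OC(C)(C)C(C)(C)O2)cc1O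
F7 | step 13 | tert-butyl{[(2Z)-2-iodobut-2-en-1-yl]oxy}dimethylsilane | C/C=C(\I)CO[Si](C)(C)C(C)(C)C
F8 | step 13 | (2R,3S)-5-acetyl-6-[(tert-butyldimethylsilyl)oxy]-2-(prop-1-en-2-yl)-2,3-dihydro-1-benzofuran-3-yl (2Z)-2-{[(tert-butyldimethylsilyl)oxy]methyl}but-2-enoate | C=C(C)[C@H]1Oc2cc(O[Si](C)(C)C(C)(C)C)c(C(C)=O)cc2[C@@H]1OC(=O)/C(=C\C)CO[Si](C)(C)C(C)(C)C
F9 | step 13 | (2R,3S)-5-acetyl-6-hydroxy-2-(prop-1-en-2-yl)-2,3-dihydro-1-benzofuran-3-yl (2Z)-2-(hydroxymethyl)but-2-enoate | C=C(C)[C@H]1Oc2cc(O)c(C(C)=O)cc2[C@@H]1OC(=O)/C(=C\C)CO
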